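The readings stem from a simulated flask from invented constants, and the scatter is random.

- A first-order rate constant carries no concentration, so once reversible first-order steps have come level, each species holds the same share of the charge whatever the starting [substrate]; we take this charge-blind case as the zero of our scale.

| flask | substrate | remark | time |
|---|---|---|---|
| north-west | 0.63 M | run made earlier |  |
| south-west | 0.99 M | run made earlier |  |
| flask | 0.45 M |  | 80 min |

- north-west (time / min: isomer of the product B / %, target / %, substrate / %): 5.00: 27, 1, 5; 10.0: 20, 4, 6; 20.0: 14, 1, 6; 30.0: 11, 0, 5; 60.0: 9, 3, 5
- south-west (time / min: isomer of the product B / %, target / %, substrate / %): 12.0: 15, 1, 5; 25.0: 11, 3, 4; 40.0: 11, 1, 3; 50.0: 9, 0, 6; 60.0: 11, 1, 2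

(scatter of a reading: 1.5 percentage points)

- the analysis behind the earlier runs scatters by 1.5 percentage points, standard deviation
- the reaction counts as stopped when no species that holds the substrate changes by six tenths of a point or more over the second half of the time

- at 80 min, what has stopped the reaction, if anything has (it is still moving / all of the substrate has reacted / forward and back rates have come level)
- the isomer of the product B standing at 80 min, as a percentage of the substrate charged

- The isomer of the product B looks flat from 30.0 min in the north-west run, where its late readings average 10.0%, and from 25.0 min in the south-west run, where they average 10.5%; the gap of 0.5 percentage points is smaller than the 1.3 points that scatter gives such a difference, so these runs show no departure from the zero.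
- We therefore pool them: the plateau share, the mean of the late readings of the isomer of the product B as a percentage of the charge, is 10.3%, give or take 0.61 points, and we read it as thermodynamic control after the high early readings.
- Even if time scaled with the charge, our flask at 80 min would match the north-west run at 57.1 min, later than 30.0 min, and late substrate readings of the two runs, averaging 4.17%, show it has not run out in them, so we expect level rates and 10.3% in our flask.
- The forecast also says that forward and back rates have come level, with 10.5%, slightly above our figure, noting “the plateau barely depends on charge”.
- In the flask at 80 min, forward and back rates have come level, and the isomer of the product B stands at 11.4%, so the forecast holds on both questions.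

    isomer of the product B ⇌ substrate (k = 0.0110 s⁻¹)
    substrate ⇌ target (K = 0.260, k = 0.0420 s⁻¹)
    isomer of the product A ⇌ isomer of the product B (K = 12.0, k = 0.290 s⁻¹)
    substrate ⇌ dormant form (K = 25.0, k = 0.0160 s⁻¹)
    target ⇌ isomer of the product A (K = 1.10, k = 0.0400 s⁻¹)
    substrate → decomposition product (k = 3.30 × 10⁻⁵ s⁻¹)

- In this flask the conversion of substrate into dormant form had 97% of its turnover up to 80 min behind it by 16.0 min, and between 8.00 min and 40.0 min the dormant form rose from 69.1% to 83.0% as the isomer of the product B fell from 21.8% to 11.4%. From then to 80 min both kept those figures to the digits shown, while the decomposition product crept from 0.407% to 0.670%. For the forecast to be 5 points off, the time would have had to be as short as 11.9 min, where the answer in this flask has moved by that much.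
- For the neighbouring flask with 1.8 M of substrate, the plateau share again gives 10.3% at 80 min; the computed value there is 11.4%.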